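**Plan**

- Retrosynthetic cuts: (a) C5–C6 of the benzene ring (an ester carbon and the methyl carbon of an acetyl group); (b) C7–C8 (the acetyl carbonyl carbon and the lateral CH2 of a 2-ethyl-4-pyranone); (c) C4–C4a and O1–C8a of the pyranone. Cut (c) gives an acylketene (C2, C3, C4, O1 and the C31 chain, from dotriacontanoic acid and Meldrum's acid) and the pyrrolidine enamine of methyl 3-oxopentanoate (C8a, C4a, C5, C8 and the 8-methyl).
- Forward order: the 4-pyranone ring is made first and already carries the chain, an ester on C3 and an ethyl group on C2; one acetyl unit is then attached to the ethyl CH2; the benzene ring is closed last.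
- Enabling feature: in the target, ring C4a–C5–C6–C7–C8–C8a has 1,3-related hydroxyls on C5 and C7 and its methyl on C8, next to C8a, which holds ring oxygen O1. C4a/C5 therefore map onto C3 of a 4-pyranone and its ester, C8a/C8/CH3 onto C2 and its ethyl group, and C6/C7 onto one acetyl unit. Ester and 2-oxopropyl arm thus sit cis on one C=C, and the methyl position is fixed before the ring closes (no 6-methyl/8-methyl ambiguity).
- Stereochemistry: the target has no stereocentre. The single racemic centre of the cyclisation precursor becomes aromatic C8, and the enamine geometry disappears when the pyranone forms.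

Key step: step 6

Assumption: dotriacontanoic acid is taken as a purchasable fatty acid, the acyl Meldrum's acid is drawn as its enol, and the enolate steps are set at −40 °C in dilute THF because the C31 chain limits solubility in colder ether solvents.

**Route**

Step 1
Reactants: 1 dotriacontanoic acid (lacceroic acid)
Product: 2 dotriacontanoyl chloride
Conditions: (COCl)2 (1.5 equiv), DMF (cat.), PhMe, 50 °C; evaporate, use crude
Reagents that add atoms: oxalyl chloride, ClC(=O)C(=O)Cl
Why: Catalytic DMF and oxalyl chloride form the Vilsmeier chloroiminium salt, which turns the acid into its chloride with loss of gases only (standard acyl chloride formation), and warm toluene keeps the C32 acid in solution.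

Step 2
Reactants: 2 dotriacontanoyl chloride; 3 Meldrum's acid (2,2-dimethyl-1,3-dioxane-4,6-dione)
Product: 4 5-(1-hydroxydotriacontylidene)-2,2-dimethyl-1,3-dioxane-4,6-dione
Conditions: pyridine (2.2 equiv), DMAP (cat.), CH2Cl2, 0 °C to rt; wash with 1 M HCl
Reagents that add atoms: none
Why: The acidic methylene of Meldrum's acid is C-acylated by the acid chloride under pyridine/DMAP (C-acylation of Meldrum's acid), and the product rests as its hydrogen-bonded enol, which stops a second acylation.

Step 3
Reactants: 5 methyl 3-oxopentanoate; 6 pyrrolidine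
Product: 7 methyl (E)-3-(pyrrolidin-1-yl)pent-2-enoate
Conditions: 6 (1.2 equiv), p-TsOH·H2O (cat.), PhMe, reflux, Dean–Stark
Reagents that add atoms: none
Why: Condensation of the ketone carbonyl with the secondary amine under azeotropic removal of water (enamine formation) should give the conjugated vinylogous carbamate as its stable E isomer, whose geometry plays no role later.

Step 4
Reactants: 4 5-(1-hydroxydotriacontylidene)-2,2-dimethyl-1,3-dioxane-4,6-dione; 7 methyl (E)-3-(pyrrolidin-1-yl)pent-2-enoate
Product: 10 methyl 2-ethyl-6-hentriacontyl-4-oxo-4H-pyran-3-carboxylate, via acylketene 8 (not isolated), via dihydropyranone aminal 9 (not isolated)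
Conditions: PhMe, 105 °C, slow addition of 4 to 7 (1.5 equiv); then TFA, rt
Reagents that add atoms: none
Why: Thermal fragmentation of 4 (loss of acetone and CO2) gives acylketene 8, which the nucleophilic β-carbon of the tertiary enamino ester captures in a formal hetero-[4+2] cycloaddition (C-acylation, then closure of the acyl oxygen onto the iminium carbon) to aminal 9, and acid-promoted β-elimination of pyrrolidine aromatises it to the 4-pyranone, the established acylketene–enamine route to 4-pyranones.

Step 5
Reactants: 10 methyl 2-ethyl-6-hentriacontyl-4-oxo-4H-pyran-3-carboxylate; 11 N-methoxy-N-methylacetamide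
Product: 13 methyl 6-hentriacontyl-4-oxo-2-(3-oxobutan-2-yl)-4H-pyran-3-carboxylate (racemic), via tetrahedral Weinreb adduct 12 (not isolated)
Conditions: LiN(SiMe3)2 (2.2 equiv), THF (dilute), −40 °C; 11 (1.5 equiv), −40 to 0 °C; 1 M HCl
Reagents that add atoms: none
Why: LiN(SiMe3)2 removes a lateral proton reversibly, so the anion should settle on the ethyl CH2 at C2, the only site vinylogous to both the C4 carbonyl and the C3 ester, and this extended enolate is C-acylated by the Weinreb amide through adduct 12, whose collapse is pulled forward by the second equivalent of base deprotonating the acidic methine of the product (lateral metalation and Claisen-type acylation of a 2-alkyl-4-pyranone); the new stereocentre forms racemic and is erased in step 6.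

Step 6
Reactants: 13 methyl 6-hentriacontyl-4-oxo-2-(3-oxobutan-2-yl)-4H-pyran-3-carboxylate
Product: 15 2-hentriacontyl-5,7-dihydroxy-8-methyl-4H-chromen-4-one (target), via cyclic trione 14 (not isolated)
Conditions: LiN(i-Pr)2 (3.3 equiv), THF (dilute), −40 °C to rt; 1 M HCl
Reagents that add atoms: none
Why: Proposed new method: LiN(i-Pr)2 first removes the C–H flanked by the ketone and pyranone C2 of 13 and then a proton of the terminal acetyl methyl; the terminal carbon of this 1,3-dianion adds to the ester carbonyl held cis to it on the C2=C3 bond of the pyranone, methoxide leaves, and trione 14 enolises to the bis-phenoxide of 15, which makes the sequence irreversible. The closest known reaction type is the base-mediated Dieckmann/Claisen cyclisation of 2-(2-oxopropyl)benzoates to naphthalene-1,3-diols, together with Claisen-type aromatisations of pyranone-masked polyketo esters; new here is the 4-pyranone-3-carboxylate as the platform. The one ring closed is the carbocycle C4a–C5–C6–C7–C8–C8a, through the C5–C6 bond, in a 6-(enolendo)-exo-trig closure, a favoured mode of enolate ring closure. No stereocentre is created, since the racemic centre of 13 becomes aromatic C8. The step needs C-acylation by the methyl-derived enolate carbon rather than closure of the ketone enolate oxygen onto the ester (enol lactone) or retro-Claisen loss of the acetyl group; complete dianion formation at −40 °C before warming, the non-nucleophilic amide base and the aromatic sink should secure this. Closure onto the ring carbonyl C4 is geometrically excluded because C4 lies trans to the side chain across C2=C3.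

**Compound list**

1 | dotriacontanoic acid (lacceroic acid) | CCCCCCCCCCCCCCCCCCCCCCCCCCCCCCCC(=O)O | starting material
2 | dotriacontanoyl chloride | CCCCCCCCCCCCCCCCCCCCCCCCCCCCCCCC(=O)Cl | intermediate
3 | Meldrum's acid (2,2-dimethyl-1,3-dioxane-4,6-dione) | CC1(C)OC(=O)CC(=O)O1 | starting material
4 | 5-(1-hydroxydotriacontylidene)-2,2-dimethyl-1,3-dioxane-4,6-dione | CCCCCCCCCCCCCCCCCCCCCCCCCCCCCCCC(O)=C1C(=O)OC(C)(C)OC1=O | intermediate
5 | methyl 3-oxopentanoate | CCC(=O)CC(=O)OC | starting material
6 | pyrrolidine | C1CCNC1 | starting material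
7 | methyl (E)-3-(pyrrolidin-1-yl)pent-2-enoate | CC/C(=C\C(=O)OC)N1CCCC1 | intermediate
8 | tetratriacont-1-ene-1,3-dione (dotriacontanoylketene) | CCCCCCCCCCCCCCCCCCCCCCCCCCCCCCCC(=O)C=C=O | intermediate (not isolated)
9 | methyl 2-ethyl-6-hentriacontyl-4-oxo-2-(pyrrolidin-1-yl)-3,4-dihydro-2H-pyran-3-carboxylate (mixture of diastereomers) | CCCCCCCCCCCCCCCCCCCCCCCCCCCCCCCC1=CC(=O)C(C(=O)OC)C(CC)(N2CCCC2)O1 | intermediate (not isolated)
10 | methyl 2-ethyl-6-hentriacontyl-4-oxo-4H-pyran-3-carboxylate | CCCCCCCCCCCCCCCCCCCCCCCCCCCCCCCc1cc(=O)c(C(=O)OC)c(CC)o1 | intermediate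
11 | N-methoxy-N-methylacetamide | CC(=O)N(C)OC | starting material
12 | lithium 3-[6-hentriacontyl-3-(methoxycarbonyl)-4-oxo-4H-pyran-2-yl]-2-[methoxy(methyl)amino]butan-2-olate (mixture of diastereomers) | CCCCCCCCCCCCCCCCCCCCCCCCCCCCCCCc1cc(=O)c(C(=O)OC)c(C(C)C(C)([O-])N(C)OC)o1.[Li+] | intermediate (not isolated)
13 | methyl 6-hentriacontyl-4-oxo-2-(3-oxobutan-2-yl)-4H-pyran-3-carboxylate (racemic) | CCCCCCCCCCCCCCCCCCCCCCCCCCCCCCCc1cc(=O)c(C(=O)OC)c(C(C)C(C)=O)o1 | intermediate
14 | 2-hentriacontyl-8-methyl-4H-chromene-4,5,7(6H,8H)-trione (racemic) | CCCCCCCCCCCCCCCCCCCCCCCCCCCCCCCC1=CC(=O)C2=C(O1)C(C)C(=O)CC2=O | intermediate (not isolated)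
15 | 2-hentriacontyl-5,7-dihydroxy-8-methyl-4H-chromen-4-one | CCCCCCCCCCCCCCCCCCCCCCCCCCCCCCCc1cc(=O)c2c(O)cc(O)c(C)c2o1 | target

**Step count and risks**

Total steps: 6. Longest linear sequence: 5 steps (1 → 2 → 4 → 10 → 13 → 15; the enamine branch 5 + 6 → 7 is one step and joins at step 4).

Steps most likely to fail:

Step 6. The risks are acyl transfer to oxygen instead of carbon (the ketone enolate oxygen closing onto the ester), cleavage of the acetyl group by the methoxide that is released, or an incomplete second deprotonation that leaves the unreactive mono-anion. The fallback gives up the late benzannulation and uses classical chromone chemistry on a differentiated phloroacetophenone; it sets out from 2 and comes back at 15. The purchasable 1-(2-hydroxy-4,6-dimethoxy-3-methylphenyl)ethan-1-one F1, whose only free hydroxyl lies next to the ring methyl, is converted with LiN(SiMe3)2 (3.3 equiv, THF, −78 to −10 °C) into its phenoxide–enolate dianion and acylated with 2. This should give 1-(2-hydroxy-4,6-dimethoxy-3-methylphenyl)tetratriacontane-1,3-dione F2; any aryl ester formed first rearranges under the excess base (Baker–Venkataraman rearrangement). Cyclodehydration (cat. H2SO4, AcOH, 90 °C) should give 2-hentriacontyl-5,7-dimethoxy-8-methyl-4H-chromen-4-one F3, in which the methyl can only be on C8 because the pyranone oxygen is the hydroxyl that flanked it. BBr3 (CH2Cl2, −78 °C to reflux) then cleaves both methyl ethers to 15; a Lewis acid is chosen over hot HBr so that ring opening and reclosure (Wessely–Moser rearrangement) cannot interchange the 8-methyl and 6-methyl series.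

Step 5. The risks are competing metalation at the CH2 of the C31 chain on C6 and an unfavourable addition equilibrium between the strongly stabilised, hindered secondary anion and the Weinreb amide, so that substrate returns unchanged or is acetylated at the wrong site. The fallback places the acetyl unit, masked as a dioxolane, before the pyranone is made and needs no lateral metalation; it sets out from 4 (with a new enamine partner) and comes back at 13.
- Ethyl 2-methyl-3-oxobutanoate F4 is ketalised with ethylene glycol (p-TsOH, PhMe, Dean–Stark) to ethyl 2-(2-methyl-1,3-dioxolan-2-yl)propanoate F5.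
- F5 is saponified (LiOH, aqueous THF) to 2-(2-methyl-1,3-dioxolan-2-yl)propanoic acid F6.
- F6 is activated with 1,1'-carbonyldiimidazole to 1-(1H-imidazol-1-yl)-2-(2-methyl-1,3-dioxolan-2-yl)propan-1-one F7, which is not isolated, and homologated with KO2CCH2CO2Me, MgCl2 and Et3N (Masamune–Brooks homologation) to methyl 4-(2-methyl-1,3-dioxolan-2-yl)-3-oxopentanoate F8.
- Condensation of F8 with 6 gives methyl (E)-4-(2-methyl-1,3-dioxolan-2-yl)-3-(pyrrolidin-1-yl)pent-2-enoate F9.
- F9 is heated with 4 in toluene as in step 4 and passes through 8 and methyl 6-hentriacontyl-2-[1-(2-methyl-1,3-dioxolan-2-yl)ethyl]-4-oxo-2-(pyrrolidin-1-yl)-3,4-dihydro-2H-pyran-3-carboxylate F10. Anhydrous TFA should give methyl 6-hentriacontyl-2-[1-(2-methyl-1,3-dioxolan-2-yl)ethyl]-4-oxo-4H-pyran-3-carboxylate F11.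
- Brief treatment of F11 with aqueous TFA at room temperature removes the dioxolane and gives 13. The acid is kept mild so that the freed ketone does not close onto the ester as an enol lactone.

Step 4. The risks are proton transfer from the strongly acidic acyl Meldrum's acid to the enamine, which stalls the fragmentation and exposes the enamine to hydrolysis, and self-condensation of the acylketene before it is captured. The fallback stores the acylketene in a neutral form; it sets out from 4 and comes back at 10. Heating 4 in toluene with an excess of acetone should give 6-hentriacontyl-2,2-dimethyl-4H-1,3-dioxin-4-one F12 with loss of CO2. F12 is then heated with 7 in xylene at 130–140 °C, where retro-[4+2] loss of acetone regenerates 8 without any acid present and next to its trap, and TFA treatment of the resulting 9 gives 10.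

**Further compounds**

F1 | step 6 | 1-(2-hydroxy-4,6-dimethoxy-3-methylphenyl)ethan-1-one | CC(=O)c1c(O)c(C)c(OC)cc1OC
F2 | step 6 | 1-(2-hydroxy-4,6-dimethoxy-3-methylphenyl)tetratriacontane-1,3-dione | CCCCCCCCCCCCCCCCCCCCCCCCCCCCCCCC(=O)CC(=O)c1c(O)c(C)c(OC)cc1OC
F3 | step 6 | 2-hentriacontyl-5,7-dimethoxy-8-methyl-4H-chromen-4-one | CCCCCCCCCCCCCCCCCCCCCCCCCCCCCCCc1cc(=O)c2c(OC)cc(OC)c(C)c2o1
F4 | step 5 | ethyl 2-methyl-3-oxobutanoate (racemic) | CCOC(=O)C(C)C(C)=O
F5 | step 5 | ethyl 2-(2-methyl-1,3-dioxolan-2-yl)propanoate (racemic) | CCOC(=O)C(C)C1(C)OCCO1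
F6 | step 5 | 2-(2-methyl-1,3-dioxolan-2-yl)propanoic acid (racemic) | CC(C(=O)O)C1(C)OCCO1
F7 | step 5 | 1-(1H-imidazol-1-yl)-2-(2-methyl-1,3-dioxolan-2-yl)propan-1-one (racemic) | CC(C(=O)n1ccnc1)C1(C)OCCO1
F8 | step 5 | methyl 4-(2-methyl-1,3-dioxolan-2-yl)-3-oxopentanoate (racemic) | COC(=O)CC(=O)C(C)C1(C)OCCO1
F9 | step 5 | methyl (E)-4-(2-methyl-1,3-dioxolan-2-yl)-3-(pyrrolidin-1-yl)pent-2-enoate (racemic) | CC(C1(C)OCCO1)/C(=C\C(=O)OC)N1CCCC1
F10 | step 5 | methyl 6-hentriacontyl-2-[1-(2-methyl-1,3-dioxolan-2-yl)ethyl]-4-oxo-2-(pyrrolidin-1-yl)-3,4-dihydro-2H-pyran-3-carboxylate (mixture of diastereomers) | CCCCCCCCCCCCCCCCCCCCCCCCCCCCCCCC1=CC(=O)C(C(=O)OC)C(C(C)C2(C)OCCO2)(N2CCCC2)O1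
F11 | step 5 | methyl 6-hentriacontyl-2-[1-(2-methyl-1,3-dioxolan-2-yl)ethyl]-4-oxo-4H-pyran-3-carboxylate (racemic) | CCCCCCCCCCCCCCCCCCCCCCCCCCCCCCCc1cc(=O)c(C(=O)OC)c(C(C)C2(C)OCCO2)o1
F12 | step 4 | 6-hentriacontyl-2,2-dimethyl-4H-1,3-dioxin-4-one | CCCCCCCCCCCCCCCCCCCCCCCCCCCCCCCC1=CC(=O)OC(C)(C)O1
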